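The charges differ in one amount, the stray impurity, which stands at 32 µM in the north-west run and 61 µM in Monday's flask, below c(free catalyst) of 0.50 mM.

| setting | north-west | south-west | Monday's | Sunday's |
|---|---|---|---|---|
| left-handed substrate | 10 mM | 10 mM | 10 mM | 10 mM |
| right-handed substrate | 10 mM | 10 mM | 10 mM | 10 mM |
| partner | 30 mM | 30 mM | 30.0 mM | 30.0 mM |
| protic impurity | 10 mM | 10 mM | 10.0 mM | 10.0 mM |
| free catalyst | 0.50 mM | 0.50 mM | 0.50 mM | 0.50 mM |
| stray impurity | 32 µM | 52 µM | 61 µM | 40 µM |
| remark | run made earlier | run made earlier |  |  |
| time |  |  | 6.0 d | 6.0 d |

| run | time / d | right-handed substrate / % | left-handed substrate / % |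
|---|---|---|---|
| north-west | 0.625 | 48 | 22 |
| north-west | 1.25 | 47 | 11 |
| north-west | 2.00 | 50 | 4 |
| north-west | 3.00 | 47 | 0 |
| north-west | 4.00 | 46 | 3 |
| south-west | 0.625 | 47 | 22 |
| south-west | 1.25 | 46 | 11 |
| south-west | 2.00 | 49 | 3 |
| south-west | 3.00 | 48 | 3 |
| south-west | 4.00 | 50 | 2 |

(readings scatter by 1.5 percentage points)

- free catalyst is single-handed; left-handed substrate and right-handed substrate are mirror images of each other, charged as a racemate, each of them at the stated concentration
- an excess is below zero if the other one leads

- which one finishes higher in excess of right-handed substrate over left-handed substrate among what is left of the two ("neither" within 2 percentage points) (Monday's / Sunday's / neither)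
- excess of right-handed substrate over left-handed substrate among what is left of the two at the end, Monday's
- excess of right-handed substrate over left-handed substrate among what is left of the two at the end, Sunday's

Read the left-handed column of the north-west run first. It gives 22% at 0.625 d and 11% at 1.25 d, so half goes in one interval. The south-west run, with more stray impurity, gives 22% and 11%, the same pair. A fall by equal fractions in equal times reads as a pseudo-first-order loss, with the rate following c(left-handed substrate). The quantity to carry is therefore the half-life of left-handed substrate, the time in which c(left-handed substrate) falls to half its value: 0.625 d, as read from these readings.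

The right-handed column of the north-west run goes from 48% to 46%, a drift of 2 percentage points against a scatter of 1.5 points. The last left-handed readings, 3% and 2%, are too near the scatter to test the halving further.

My own reckoning runs the half-life on from 11% at 1.25 d. Because it is short against 6.0 d, 0.0567% remains. Beside 46% of right-handed substrate, that is an excess of 99.8% for both Monday's and Sunday's flasks, assuming that 61 µM still leaves the half-life unchanged.

The forecast is more cautious, with 95% for Monday's, 95% for Sunday's and neither as the answer to which finishes higher. It sees in the late readings “a weak hint of a stall or small floor”.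

The flasks give 99.4% for Monday's and 99.5% for Sunday's, so the answer is neither.

    partner → decomposition product (k = 9.79 × 10⁻⁸ s⁻¹)
    partner + catalyst intermediate B → free catalyst + right-handed product (k = 0.00109 M⁻¹ s⁻¹)
    free catalyst + right-handed substrate ⇌ catalyst intermediate B (K = 48.0 M⁻¹, k = 42.0 M⁻¹ s⁻¹)
    partner + protic impurity → quenched reagent (k = 0.185 M⁻¹ s⁻¹)
    partner + catalyst intermediate A → free catalyst + left-handed product (k = 0.0947 M⁻¹ s⁻¹)
    free catalyst + left-handed substrate ⇌ catalyst intermediate A (K = 40.8 M⁻¹, k = 1.17 M⁻¹ s⁻¹)
    free catalyst + stray impurity → spent catalyst (k = 480 M⁻¹ s⁻¹)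

Carried to Monday's flask, 0.625 d gave 0.0567% of left-handed substrate at 6.0 d, and the flask holds 0.138%. Carried to a reading of Monday's flask at 40 h, it gives 6.93% and an excess of 74.8%, and the flask shows 6.97% and 74.6%. At 0.00160 d in Monday's flask, protic impurity uses partner 110 times as fast as catalyst intermediate A does. The excess of that reading at 40 h stands 20 points below the forecast's 95% for the end of Monday's flask.

(The runs are calculated for substances that don't exist, and the scatter is random.)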